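**Plan**

1. Retrosynthesis (ring numbered as in the target name: C-1 carries the acid chain, C-2 is the quaternary centre, C-3 carries the secondary methyl, C-6 the isopropylidene). The indole C-3–CH2 bond is cut first (reductive alkylation of indole by a neopentyl aldehyde). Then the ring bonds C-6–C-1 and C-3–C-2 are cut together in a [4+2] sense.
2. Enabling feature: C-2 (CH3, CH2-indolyl) and C-1 (H, chain), with CH3 cis to the chain, are the two carbons of an (E)-2-methyl-2-enal whose formyl carbon becomes the CH2 link. C-3 to C-6, with the methyl on C-3, are an (E)-propenyl diene. The exocyclic C-6=C(CH3)2 next to the C-5 methylene is the dehydrated acetone aldol of a C-5 ketone.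
3. Helpers: a silyloxy group on C-5 (ketone oxidation level) and a silyl-protected acetone-aldol unit on C-6 of the diene. They give regiocontrol and reactivity in the cycloaddition, then the isopropylidene by beta-elimination, then acid stability (as enone and dienyl triflate) for the indole alkylation. The oxygen is removed as the enol triflate and the ring C=C by diimide.
4. Forward order: aldol and bis-silylation give the diene; a Wittig reaction gives the enal; the catalytic asymmetric Diels–Alder reaction closes the only carbocycle; then unmasking, triflation, indole attachment, deoxygenation, saturation and ester hydrolysis.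
5. Stereochemistry: absolute configuration from the chiral oxazaborolidinium catalyst; C-1/C-2 from the (E)-enal; C-3 from the (E)-propenyl terminus and the endo (formyl) transition state. No later step touches these three centres.

Key step: step 4

Remark: the sense of facial selection of the catalyst is taken from its accepted pre-transition-state model for 2-substituted enals (formyl C–H···O contact, s-trans enal, one face shielded by an aryl group); this predicts addition to the Re face of the formyl-bearing carbon with the (S)-catalyst.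

**Route**

Step 1
Reactants: 1 (E)-pent-3-en-2-one; 2 acetone
Product: 4 (2E)-6-hydroxy-6-methylhept-2-en-4-one, via lithium (E)-penta-1,3-dien-2-olate 3 (not isolated)
Conditions: LiN(iPr)2, THF, −78 °C; acetone, −78 °C; AcOH quench at −78 °C
Reagents that add atoms: none
Why: Directed (crossed) aldol addition: kinetic deprotonation of the methyl ketone gives the cross-conjugated lithium enolate, which should add to acetone and be quenched cold before retro-aldol cleavage can occur.

Step 2
Reactants: 4 (2E)-6-hydroxy-6-methylhept-2-en-4-one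
Product: 6 (2E,4Z)-4,6-bis{[tert-butyl(dimethyl)silyl]oxy}-6-methylhepta-2,4-diene, via dilithium alkoxide enolate 5 (not isolated)
Conditions: LiN(iPr)2 (2.2 equiv), THF–DMPU, −78 °C; TBSOTf (2.4 equiv), −78 to 0 °C; Et3N/NaHCO3 work-up
Reagents that add atoms: tert-butyldimethylsilyl trifluoromethanesulfonate, CC(C)(C)[Si](C)(C)OS(=O)(=O)C(F)(F)F
Why: Kinetic enolisation and O-silylation (silyl dienol ether formation): the second equivalent of base should remove an alpha-prime hydrogen rather than a gamma hydrogen, the alkoxide cannot leave, and the (Z) enol ether expected in the presence of DMPU places the tertiary group on the outside of the s-cis diene.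

Step 3
Reactants: 7 methyl 4-oxobutanoate; 8 2-(triphenyl-λ5-phosphanylidene)propanal
Product: 9 methyl (4E)-5-methyl-6-oxohex-4-enoate
Conditions: PhMe, 85 °C
Reagents that add atoms: none
Why: Wittig olefination with a stabilised ylide should give the (E)-2-methyl-2-enal selectively, and the conjugated, alpha-branched product aldehyde reacts much more slowly with the ylide than the aliphatic aldehyde does.

Step 4
Reactants: 6 (2E,4Z)-4,6-bis{[tert-butyl(dimethyl)silyl]oxy}-6-methylhepta-2,4-diene; 9 methyl (4E)-5-methyl-6-oxohex-4-enoate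
Product: 10 methyl 3-[(1R,2S,5R,6R)-3-{[tert-butyl(dimethyl)silyl]oxy}-2-(2-{[tert-butyl(dimethyl)silyl]oxy}propan-2-yl)-6-formyl-5,6-dimethylcyclohex-3-en-1-yl]propanoate
Conditions: (S)-3,3-diphenyl-1-(2-methylphenyl)tetrahydro-1H,3H-pyrrolo[1,2-c][1,3,2]oxazaborole·HNTf2 (20 mol %), CH2Cl2, −78 to −40 °C; Et3N quench
Reagents that add atoms: none
Why: The protonated oxazaborolidine binds the formyl oxygen of 9 and the electron-rich 2-silyloxy diene 6 should add in a concerted but asynchronous, suprafacial normal-demand Diels–Alder reaction in which the bond from the enol ether carbon (future C-6) to the enal beta-carbon (future C-1) leads; the closest known reactions are oxazaborolidinium-catalysed Diels–Alder additions of 2-silyloxy-1,3-dienes to 2-substituted enals. The cyclohexene ring is closed intermolecularly by [4+2] union of the four-carbon diene and the two-carbon dienophile, both new bonds forming on one face of each partner. Regiochemistry, the selectivity this step needs most, is fixed by the silyloxy group, which makes the diene carbon next to it the nucleophilic terminus, and is reinforced by pairing of the methyl-bearing terminus with the formyl-bearing carbon. The methyl on C-2 is cis to the chain on C-1 because the (E)-enal reacts suprafacially, and the methyl on C-3 is cis to formyl because the (E)-propenyl terminus meets the boron-bound formyl group in the endo position, which is open because both diene termini carry only outside substituents. The absolute configuration comes from the catalyst, whose aryl group blocks one enal face so that the diene adds to the Re face of the formyl-bearing carbon. The stereocentre formed at the carbon carrying the silyloxypropyl group is destroyed in step 5 and needs no control.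

Step 5
Reactants: 10 the Diels–Alder adduct
Product: 12 methyl 3-[(1S,2R,3R)-2-formyl-2,3-dimethyl-5-oxo-6-(propan-2-ylidene)cyclohexyl]propanoate, via hydroxy ketone 11 (not isolated)
Conditions: aq. HF, MeCN, 0 to 23 °C; then TsOH·H2O (cat.), CH2Cl2, 23 °C
Reagents that add atoms: none
Why: Silyl ether cleavage followed by acid-catalysed aldol-type dehydration (beta-elimination through the enol): the only alkene this can give is the conjugated tetrasubstituted C-6 isopropylidene, so its position is set regiospecifically while the three stereocentres, none of them alpha to the ketone on an enolisable side, stay untouched.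

Step 6
Reactants: 12 methyl 3-[(1S,2R,3R)-2-formyl-2,3-dimethyl-5-oxo-6-(propan-2-ylidene)cyclohexyl]propanoate
Product: 14 methyl 3-[(1R,5R,6R)-6-formyl-5,6-dimethyl-2-(propan-2-ylidene)-3-{[(trifluoromethyl)sulfonyl]oxy}cyclohex-3-en-1-yl]propanoate, via potassium dienolate 13 (not isolated)
Conditions: KN(SiMe3)2 added to 12 and PhNTf2, THF, −78 °C
Reagents that add atoms: N-phenylbis(trifluoromethanesulfonimide), O=S(=O)(N(c1ccccc1)S(=O)(=O)C(F)(F)F)C(F)(F)F
Why: Kinetic enolate O-triflation: the hindered base should remove a hydrogen from the only alpha-prime methylene (C-4) and the enolate is trapped in situ, while the aldehyde has no alpha hydrogen and the ester is less acidic.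

Step 7
Reactants: 14 the dienyl triflate aldehyde; 15 1H-indole
Product: 16 methyl 3-[(1S,5R,6R)-6-(1H-indol-3-ylmethyl)-5,6-dimethyl-2-(propan-2-ylidene)-3-{[(trifluoromethyl)sulfonyl]oxy}cyclohex-3-en-1-yl]propanoate
Conditions: Et3SiH, CF3CO2H, CH2Cl2, 0 °C
Reagents that add atoms: none
Why: Reductive Friedel–Crafts alkylation of indole: acid-promoted addition of indole C-3 to the aldehyde, ionisation to the 3-alkylidene-indoleninium ion and hydride transfer from the silane should give the CH2 link, and the electron-poor dienyl triflate resists protonation so the tetrasubstituted alkene is not hydrogenated.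

Step 8
Reactants: 16 the indolylmethyl dienyl triflate
Product: 17 methyl 3-[(1S,5R,6R)-6-(1H-indol-3-ylmethyl)-5,6-dimethyl-2-(propan-2-ylidene)cyclohex-3-en-1-yl]propanoate
Conditions: Pd(OAc)2 (5 mol %), PPh3, Bu3N, HCO2H, DMF, 60 °C
Reagents that add atoms: none
Why: Palladium-catalysed formate reduction of an alkenyl triflate (oxidative addition to zerovalent palladium, formate decarboxylation, reductive elimination) should replace C–O by C–H without moving either double bond.

Step 9
Reactants: 17 the diene ester
Product: 18 methyl 3-[(1S,2R,3R)-2-(1H-indol-3-ylmethyl)-2,3-dimethyl-6-(propan-2-ylidene)cyclohexyl]propanoate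
Conditions: 2-nitrobenzenesulfonohydrazide, Et3N, CH2Cl2, 23 °C
Reagents that add atoms: none
Why: Diimide reduction: concerted syn transfer of H2 should occur only at the cis-disubstituted ring alkene, since tetrasubstituted alkenes and indoles are inert to diimide and no 1,4-addition or isomerisation is possible.

Step 10
Reactants: 18 the methyl ester
Product: 19 3-[(1S,2R,3R)-2-(1H-indol-3-ylmethyl)-2,3-dimethyl-6-(propan-2-ylidene)cyclohexyl]propanoic acid (suaveolindole)
Conditions: LiOH, THF–MeOH–H2O, 23 °C; then 1 M HCl to pH 4 at 0 °C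
Reagents that add atoms: lithium hydroxide, [Li+].[OH-]
Why: Ester saponification under mild base and careful acidification should leave the acid-sensitive isopropylidene group and the indole unchanged.

**Compound list**

1 | (E)-pent-3-en-2-one | C/C=C/C(C)=O | starting material
2 | acetone | CC(C)=O | starting material
3 | lithium (E)-penta-1,3-dien-2-olate | C/C=C/C([O-])=C.[Li+] | intermediate (not isolated)
4 | (2E)-6-hydroxy-6-methylhept-2-en-4-one | C/C=C/C(=O)CC(C)(C)O | intermediate
5 | dilithium (2E,4Z)-6-methylhepta-2,4-diene-4,6-bis(olate) | C/C=C/C([O-])=C/C(C)(C)[O-].[Li+].[Li+] | intermediate (not isolated)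
6 | (2E,4Z)-4,6-bis{[tert-butyl(dimethyl)silyl]oxy}-6-methylhepta-2,4-diene | C/C=C/C(O[Si](C)(C)C(C)(C)C)=C/C(C)(C)O[Si](C)(C)C(C)(C)C | intermediate
7 | methyl 4-oxobutanoate | COC(=O)CCC=O | starting material
8 | 2-(triphenyl-λ5-phosphanylidene)propanal | CC(C=O)=P(c1ccccc1)(c1ccccc1)c1ccccc1 | starting material
9 | methyl (4E)-5-methyl-6-oxohex-4-enoate | COC(=O)CC/C=C(\C)C=O | intermediate
10 | methyl 3-[(1R,2S,5R,6R)-3-{[tert-butyl(dimethyl)silyl]oxy}-2-(2-{[tert-butyl(dimethyl)silyl]oxy}propan-2-yl)-6-formyl-5,6-dimethylcyclohex-3-en-1-yl]propanoate | CC(C)(O[Si](C)(C)C(C)(C)C)[C@H]1C(O[Si](C)(C)C(C)(C)C)=C[C@@H](C)[C@@](C)(C=O)[C@@H]1CCC(=O)OC | intermediate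
11 | methyl 3-[(1R,2R,3R,6S)-2-formyl-6-(2-hydroxypropan-2-yl)-2,3-dimethyl-5-oxocyclohexyl]propanoate (may exist as the lactol) | CC(C)(O)[C@H]1C(=O)C[C@@H](C)[C@@](C)(C=O)[C@@H]1CCC(=O)OC | intermediate (not isolated)
12 | methyl 3-[(1S,2R,3R)-2-formyl-2,3-dimethyl-5-oxo-6-(propan-2-ylidene)cyclohexyl]propanoate | CC(C)=C1C(=O)C[C@@H](C)[C@@](C)(C=O)[C@@H]1CCC(=O)OC | intermediate
13 | potassium cross-conjugated dienolate of 12 (C-4/C-5 enolate, stereocentres as in 12) | CC(C)=C1C([O-])=C[C@@H](C)[C@@](C)(C=O)[C@@H]1CCC(=O)OC.[K+] | intermediate (not isolated)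
14 | methyl 3-[(1R,5R,6R)-6-formyl-5,6-dimethyl-2-(propan-2-ylidene)-3-{[(trifluoromethyl)sulfonyl]oxy}cyclohex-3-en-1-yl]propanoate | CC(C)=C1C(OS(=O)(=O)C(F)(F)F)=C[C@@H](C)[C@@](C)(C=O)[C@@H]1CCC(=O)OC | intermediate
15 | 1H-indole | c1ccc2[nH]ccc2c1 | starting material
16 | methyl 3-[(1S,5R,6R)-6-(1H-indol-3-ylmethyl)-5,6-dimethyl-2-(propan-2-ylidene)-3-{[(trifluoromethyl)sulfonyl]oxy}cyclohex-3-en-1-yl]propanoate | CC(C)=C1C(OS(=O)(=O)C(F)(F)F)=C[C@@H](C)[C@@](C)(Cc2c[nH]c3ccccc23)[C@@H]1CCC(=O)OC | intermediate
17 | methyl 3-[(1S,5R,6R)-6-(1H-indol-3-ylmethyl)-5,6-dimethyl-2-(propan-2-ylidene)cyclohex-3-en-1-yl]propanoate | CC(C)=C1C=C[C@@H](C)[C@@](C)(Cc2c[nH]c3ccccc23)[C@@H]1CCC(=O)OC | intermediate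
18 | methyl 3-[(1S,2R,3R)-2-(1H-indol-3-ylmethyl)-2,3-dimethyl-6-(propan-2-ylidene)cyclohexyl]propanoate | CC(C)=C1CC[C@@H](C)[C@@](C)(Cc2c[nH]c3ccccc23)[C@@H]1CCC(=O)OC | intermediate
19 | 3-[(1S,2R,3R)-2-(1H-indol-3-ylmethyl)-2,3-dimethyl-6-(propan-2-ylidene)cyclohexyl]propanoic acid (suaveolindole) | CC(C)=C1CC[C@@H](C)[C@@](C)(Cc2c[nH]c3ccccc23)[C@@H]1CCC(=O)O | target

**Step count and risks**

Total step count: 10. Longest linear sequence: 9 steps (steps 1, 2, 4, 5, 6, 7, 8, 9, 10 from 1); step 3 is the convergent branch.

Steps most likely to fail: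

Step 4. Bond formation between the hindered enol ether carbon and the substituted beta-carbon may be slow. The bulky C-6 substituent may erode the endo preference. The acid catalyst may ionise the allylic tertiary silyl ether, or the reaction may leak into a stepwise Mukaiyama–Michael path with loss of stereocontrol. Fallback: 6 and 9 are combined without catalyst in PhMe at 110 °C in a sealed tube (thermal Diels–Alder reaction of a 2-silyloxy diene with an enal). This gives the racemic endo adduct, which is resolved by preparative chromatography on a chiral stationary phase. The unwanted antipode is methyl 3-[(1S,2R,5S,6S)-3-{[tert-butyl(dimethyl)silyl]oxy}-2-(2-{[tert-butyl(dimethyl)silyl]oxy}propan-2-yl)-6-formyl-5,6-dimethylcyclohex-3-en-1-yl]propanoate F1. The fallback sets out from 6 and 9 and comes back to the route at 10.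

Step 6. Deprotonation may occur at the gamma methyl groups of the isopropylidene instead of C-4, and the base or the enolate may attack the free aldehyde. Fallback: the ketone is removed without an enolate. Setting out from 12, reductive alkylation of indole 15 (Et3SiH, CF3CO2H, CH2Cl2, 0 °C; the enone protects the alkene) gives methyl 3-[(1S,2R,3R)-2-(1H-indol-3-ylmethyl)-2,3-dimethyl-5-oxo-6-(propan-2-ylidene)cyclohexyl]propanoate F2. Luche reduction (NaBH4, CeCl3·7H2O, MeOH, −40 °C) gives methyl 3-[(1S,2R,3R)-5-hydroxy-2-(1H-indol-3-ylmethyl)-2,3-dimethyl-6-(propan-2-ylidene)cyclohexyl]propanoate F3 as a mixture of C-5 epimers. Ionic deoxygenation (Et3SiH, BF3·OEt2, CH2Cl2, −78 °C), with hydride delivery expected at the less hindered secondary end of the allyl cation, comes back to the route at 18.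

Step 7. Condensation of the hindered neopentyl aldehyde with indole may be slow, a second indole may add to give a bis(indolyl)methane, or the acid may protonate the diene. Fallback: carbon–carbon bond formation and deoxygenation are separated. Setting out from 14, bromo(indol-1-yl)magnesium (from 15 and EtMgBr, CH2Cl2–Et2O, −20 °C) should add through indole C-3 to the aldehyde to give methyl 3-[(1S,5R,6R)-6-[hydroxy(1H-indol-3-yl)methyl]-5,6-dimethyl-2-(propan-2-ylidene)-3-{[(trifluoromethyl)sulfonyl]oxy}cyclohex-3-en-1-yl]propanoate F4 (both carbinol epimers). Et3SiH with BF3·OEt2 in CH2Cl2 at −78 °C then removes the readily ionised indolyl carbinol oxygen and comes back to the route at 16.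

Further compounds
F1 | step 4 | methyl 3-[(1S,2R,5S,6S)-3-{[tert-butyl(dimethyl)silyl]oxy}-2-(2-{[tert-butyl(dimethyl)silyl]oxy}propan-2-yl)-6-formyl-5,6-dimethylcyclohex-3-en-1-yl]propanoate | CC(C)(O[Si](C)(C)C(C)(C)C)[C@@H]1C(O[Si](C)(C)C(C)(C)C)=C[C@H](C)[C@](C)(C=O)[C@H]1CCC(=O)OC
F2 | step 6 | methyl 3-[(1S,2R,3R)-2-(1H-indol-3-ylmethyl)-2,3-dimethyl-5-oxo-6-(propan-2-ylidene)cyclohexyl]propanoate | CC(C)=C1C(=O)C[C@@H](C)[C@@](C)(Cc2c[nH]c3ccccc23)[C@@H]1CCC(=O)OC
F3 | step 6 | methyl 3-[(1S,2R,3R)-5-hydroxy-2-(1H-indol-3-ylmethyl)-2,3-dimethyl-6-(propan-2-ylidene)cyclohexyl]propanoate | CC(C)=C1C(O)C[C@@H](C)[C@@](C)(Cc2c[nH]c3ccccc23)[C@@H]1CCC(=O)OC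
F4 | step 7 | methyl 3-[(1S,5R,6R)-6-[hydroxy(1H-indol-3-yl)methyl]-5,6-dimethyl-2-(propan-2-ylidene)-3-{[(trifluoromethyl)sulfonyl]oxy}cyclohex-3-en-1-yl]propanoate | CC(C)=C1C(OS(=O)(=O)C(F)(F)F)=C[C@@H](C)[C@@](C)(C(O)c2c[nH]c3ccccc23)[C@@H]1CCC(=O)OC
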